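## Analysis of the target

The target is 5,2',4'-trihydroxy-7-(3-methylbut-2-enyloxy)isoflavone. It is a 4H-chromen-4-one (ring A fused to the pyranone ring C) carrying a 2,4-dihydroxyphenyl ring B at C3, a hydrogen-bonded 5-OH and a prenyl ether at O7. It has no stereocentre, so the only stereochemical question in a synthesis is whether a transient centre is later erased. The sensitive groups are three. The prenyl aryl ether does not survive Lewis acids or quinone oxidants and can undergo Claisen rearrangement. Ring C is opened by hard nucleophiles at C2. The 2'-OH can add to C2 or cyclise oxidatively onto it. The difficulty lies in putting the aryl group on C3 while closing ring C, and in telling four phenols apart so that only O7 is alkylated. The strategy rests on C2: it is a CH bonded only to O1 and C3, so it can be the methyl carbon of an ortho methoxy group already on ring A. C3, which carries ring B and sits next to the C4 carbonyl, can then be a donor/acceptor carbene carbon. With a 2,4,6-trimethoxyphenyl ring A, the two ortho methoxy groups are equivalent, and the remaining two become the 5- and 7-oxygens.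

## Retrosynthetic reasoning

The O7–prenyl bond is cut first, leading back to tetraphenol 10 and prenyl bromide 11. The prenyl ether is the most fragile group and must come after all acidic and oxidative steps. The cut is possible without protection because the 7-OH is a vinylogous acid through the C4 carbonyl, the 5-OH is tied up in a hydrogen bond to that carbonyl, and the ring B phenols are ordinary phenols. The forward step must therefore be a monoalkylation under acidity control with one equivalent of a weak base.

The four O-protecting groups are removed next in the backward sense: the two methyl groups at O5 and O7 (10 from 9) and the two silyl groups at O2' and O4' (9 from 8). They are taken off in two separate operations, silicon by fluoride and methyl by a boron trihalide, so that each step is one well-defined event. The silyl groups are kept until the oxidation is over because a free 2'-OH next to C2 would interfere there.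

The C2=C3 double bond of isoflavone 8 is traced back to the saturated isoflavanone 7. The forward step is a dehydrogenation by a quinone. It also removes the C3 stereocentre, so the ring-forming step does not have to be stereoselective.

The key cut is C2–C3 of 7, leading to diazo ketone 6. C2 goes back to a methoxy carbon on ring A and C3 to a diazo carbon between ring B and the ketone. This is the only bond of ring C whose cleavage leaves two ordinary functions, an aryl methyl ether and the α-carbon of a deoxybenzoin, and it makes ring A symmetrical. The forward step has to deliver a carbene to a C–H bond of the ortho methoxy group faster than to the oxygen of that group or to anything on ring B. For that reason the ring B oxygens carry triisopropylsilyl groups. A methyl or benzyl ether at O2' would place activated C–H bonds at five-ring distance from the carbene. The silyl ether offers only shielded tertiary Si–CH bonds.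

The diazo group of 6 is traced back to the methylene group of deoxybenzoin 5. The forward step is a base-mediated diazo transfer from a sulfonyl azide to the doubly activated CH2.

Deoxybenzoin 5 is cut at the C3–C1' bond into aryl bromide 3 and methyl ketone 4, to be joined by palladium-catalysed enolate arylation. The other possible cut, C4–C4a by Friedel–Crafts acylation of the trimethoxyarene with an ortho-hydroxylated arylacetic acid, was not used. Under anhydride or acid activation such an acid should close to a benzofuranone, and silyl ethers put on beforehand would meet strong acid. The enolate arylation is basic, uses the phenols already silylated, and the hindered ketone 4 cannot condense with itself.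

Bromide 3 is traced back to 4-bromoresorcinol 1 and silyl chloride 2 by cutting both O–Si bonds.

## Alternatives that were turned down

Alternative 1: Ring C is cut at C3–C4 and O1–C8a. The morpholine enamine A3 of the ring B arylacetaldehyde would be acylated at carbon by the difluorobenzoyl chloride A2. Aqueous carbonate would then exchange the amine for oxygen, and the enolate oxygen would displace one of the two equivalent ortho fluorides to give the 5-fluoroisoflavone A1.
- For it: the ring closure is a well-understood addition–elimination on an ortho-fluoro aryl ketone, which the chosen closure is not. The prenyl ether is in place from the start, so no late site-selective alkylation is needed. On both points this alternative is stronger than the chosen route.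
- Against it: A1 still has the wrong atom at C5. Exchanging fluoride for hydroxyl needs an oxygen nucleophile on a chromone whose C2 is also electrophilic, so ring opening competes. The two allyl groups must then be removed with zerovalent palladium next to a prenyl ether that is itself allylic. A3 is an electron-rich, hydrolytically sensitive enamine, and A2 needs several steps of its own.
- Comparison: three delicate operations would follow the ring closure. The chosen route has one uncertain step, and that step is followed by standard operations on compounds 7 to 10. The chosen route also takes ring A from the purchasable symmetrical ketone 4.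

Alternative 2: Ring C is cut at C3–C1' and O1–C2. Anodic oxidation of the enaminone A5 in the presence of the bis-silylated resorcinol A6 would join C3 to the arene. An ortho phenol of ring A would then add to C2 with loss of dimethylamine, giving A4, which needs only desilylation.
- For it: it is the shortest of the four plans. It needs no demethylation and no late prenylation, and ring A is symmetrical. In step count it clearly beats the chosen route.
- Against it: A5 carries free phloroglucinol-type phenols and a trisubstituted alkene, and A6 is an electron-rich arene. All of these are oxidised at potentials close to that of the enaminone, so the anode has no clear preference. Carbon–carbon bond formation between an oxidised enaminone and a neutral arene is far less secure than the carbon–heteroatom versions. A5 can also close to the 3-unsubstituted chromone before any coupling, which is a dead end.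
- Comparison: both plans depend on an unproven key step. In the chosen route the reactive intermediate arises from 6 under neutral, non-oxidising conditions with the prenyl group still absent, and the competing paths are few and intramolecular.

Alternative 3: Ring C is cut at O1–C8a and C4–C4a. A fluoride source would set free the aryne from the silyl triflate A8. The enolate oxygen of the formylacetate A9 would add to the aryne carbon remote from the flanking methoxy group, and the aryl anion formed next to that methoxy group would attack the methyl ester, giving the tetramethoxyisoflavone A7.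
- For it: it is convergent and reaches the isoflavone oxidation level at once, so the dehydrogenation of 7 to 8 has no counterpart. The regiochemistry of addition to a 3-alkoxy aryne is well understood, and no diazo compound is handled. On these points it is as strong as or stronger than the chosen route.
- Against it: the enolate of A9 is ambident, and stabilised enolates usually attack arynes through carbon, which leads to C-arylation and acyl-alkylation, not to the chromone. A8 needs a multistep preparation. Because ring B carries methyl ethers, A7 still requires full demethylation to 10 and the same selective prenylation, so nothing is saved at the end.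
- Comparison: the selectivity question of the chosen route (C–H bond against oxygen) is intramolecular and biased by the twisted geometry of 6. The O-against-C question of the aryne addition is intermolecular and has no handle in the substrate.

Key step: step 4

Assumption: the target is achiral, so C3 of isoflavanone 7 is carried as a racemate and flattened in step 5; 1 and 4 are taken as purchasable.

## Route

Step 1
Reactants: 1 4-bromobenzene-1,3-diol (4-bromoresorcinol); 2 triisopropylsilyl chloride
Product: 3 1-bromo-2,4-bis(triisopropylsilyloxy)benzene
Conditions: 2 (2.3 equiv), imidazole (5 equiv), DMF, rt to 40 °C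
Reagents that add atoms: triisopropylsilyl chloride 2, CC(C)[Si](Cl)(C(C)C)C(C)C
Why: Standard O-silylation of phenols through the N-silylimidazolium species; both phenols react, and the bulky silyl groups chosen here are the ones that must later survive base, a carbene and a quinone.

Step 2
Reactants: 3 1-bromo-2,4-bis(triisopropylsilyloxy)benzene; 4 1-(2,4,6-trimethoxyphenyl)ethanone
Product: 5 2-[2,4-bis(triisopropylsilyloxy)phenyl]-1-(2,4,6-trimethoxyphenyl)ethanone
Conditions: 4 (1.2 equiv), Pd2(dba)3 (2 mol %), XPhos (8 mol %), anhydrous K3PO4 (2.5 equiv), toluene, 100 °C
Reagents that add atoms: none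
Why: Buchwald–Hartwig-type α-arylation of a methyl ketone: zerovalent palladium inserts into the C–Br bond of 3, the enolate of 4 binds, and reductive elimination forms C3–C1'. The hindered ketone cannot self-condense, the product flanked by two ortho-substituted rings should resist a second arylation, and the phosphate base spares the aryl silyl ethers.

Step 3
Reactants: 5 2-[2,4-bis(triisopropylsilyloxy)phenyl]-1-(2,4,6-trimethoxyphenyl)ethanone
Product: 6 2-diazo-2-[2,4-bis(triisopropylsilyloxy)phenyl]-1-(2,4,6-trimethoxyphenyl)ethanone
Conditions: p-ABSA (1.3 equiv), DBU (1.5 equiv), MeCN, 0 °C to rt, dark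
Reagents that add atoms: 4-acetamidobenzenesulfonyl azide (p-ABSA), CC(=O)Nc1ccc(cc1)S(=O)(=O)N=[N+]=[N-]
Why: Regitz diazo transfer: the CH2 between aryl and carbonyl is the only acidic site, its enolate attacks the terminal nitrogen of the sulfonyl azide, and the triazene anion collapses to the diazo ketone and the sulfonamide, as is usual for benzyl aryl ketones.

Step 4
Reactants: 6 2-diazo-2-[2,4-bis(triisopropylsilyloxy)phenyl]-1-(2,4,6-trimethoxyphenyl)ethanone
Product: 7 racemic 3-[2,4-bis(triisopropylsilyloxy)phenyl]-5,7-dimethoxy-2,3-dihydro-4H-chromen-4-one (5,7-dimethoxy-2',4'-bis(triisopropylsilyloxy)isoflavanone)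
Conditions: Rh2(O2CCPh3)4 (1 mol %), CH2Cl2, 40 °C, slow addition of 6, argon
Reagents that add atoms: none
Why: Proposed new method: Rh2(O2CCPh3)4, a divalent rhodium paddlewheel, adds to the diazo carbon of 6 and expels N2 to give an electrophilic donor/acceptor carbene at C3, flanked by ring B and the C4 carbonyl and free of β-hydrogens, so no 1,2-shift can drain it. Because the 2,6-dimethoxyaryl ketone is twisted out of conjugation, one ortho methoxy group sits over the carbene carbon, and a concerted, asynchronous three-centre insertion into one of its C–H bonds, which are activated by the oxygen lone pair, should form C2–C3. The closest known reaction types are the insertion of dirhodium donor/acceptor carbenes into C–H bonds of methyl ethers and the intramolecular insertions next to ether oxygen that give dihydrobenzofurans and chroman-4-ones; a six-ring insertion into an aryl methyl ether is not established. Ring C closes as a six-membered ring by 1,6-insertion through a chair-like transition state made of C3, C4, C4a, C8a, O1 and the methyl carbon. C3 becomes a stereocentre without any controlling element (achiral catalyst, racemate), which is of no consequence because step 5 flattens it. The step needs selectivity for C–H insertion over oxonium ylide formation at the same oxygen, over Wolff rearrangement and over attack on ring B: a methyl oxonium ylide has no group that migrates readily and should revert, the rhodium-bound carbene is less prone to rearrange than a free ketocarbene, and the silyl ethers of ring B offer only hindered tertiary Si–CH bonds that are not activated by oxygen and are screened by the bulky triphenylacetate ligands. The two ortho methoxy groups are equivalent, so only one constitution can result.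

Step 5
Reactants: 7 racemic 5,7-dimethoxy-2',4'-bis(triisopropylsilyloxy)isoflavanone
Product: 8 3-[2,4-bis(triisopropylsilyloxy)phenyl]-5,7-dimethoxy-4H-chromen-4-one
Conditions: DDQ (1.5 equiv), 1,4-dioxane, 100 °C
Reagents that add atoms: none
Why: Quinone dehydrogenation of a chroman-4-one to a chromone: the enol of 7 gives up hydride from C2, where O1 stabilises the developing cation, and loss of the C3 proton leaves the conjugated pyranone. The silyl ethers keep ring B from being oxidised and keep O2' from closing onto C2.

Step 6
Reactants: 8 3-[2,4-bis(triisopropylsilyloxy)phenyl]-5,7-dimethoxy-4H-chromen-4-one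
Product: 9 3-(2,4-dihydroxyphenyl)-5,7-dimethoxy-4H-chromen-4-one
Conditions: Bu4NF (2.4 equiv), AcOH (2.4 equiv), THF, 0 °C
Reagents that add atoms: none
Why: Fluoride-induced cleavage of aryl silyl ethers, driven by the Si–F bond and the good phenoxide leaving group; acetic acid buffers the medium so that no basic species attacks C2 of ring C.

Step 7
Reactants: 9 3-(2,4-dihydroxyphenyl)-5,7-dimethoxy-4H-chromen-4-one
Product: 10 3-(2,4-dihydroxyphenyl)-5,7-dihydroxy-4H-chromen-4-one (2'-hydroxygenistein)
Conditions: BBr3 (8 equiv), CH2Cl2, −78 °C to rt; then ice-water
Reagents that add atoms: none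
Why: Lewis-acid cleavage of aryl methyl ethers: boron binds the ether oxygen and bromide attacks the methyl carbon in an SN2 step. The 5-OMe goes first with chelation to the C4 carbonyl and the 7-OMe follows at room temperature, while the chromone core is inert and hydrolysis frees the phenols.

Step 8
Reactants: 10 3-(2,4-dihydroxyphenyl)-5,7-dihydroxy-4H-chromen-4-one; 11 1-bromo-3-methylbut-2-ene (prenyl bromide)
Product: 12 3-(2,4-dihydroxyphenyl)-5-hydroxy-7-(3-methylbut-2-enyloxy)-4H-chromen-4-one (target)
Conditions: K2CO3 (1.0 equiv), 11 (1.05 equiv), DMF, 0 °C to rt
Reagents that add atoms: prenyl bromide 11, CC(C)=CCBr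
Why: Williamson ether synthesis under acidity control: the 7-OH, a vinylogous carboxylic acid through the C4 carbonyl, is expected to be the most acidic phenol by a few pKa units, so one equivalent of carbonate should form only the 7-phenoxide. The 5-OH is locked in a hydrogen bond to the carbonyl, the ring B phenols stay protonated, and SN2 at the primary allylic bromide gives the O7 ether.

## Compound list

1 | 4-bromobenzene-1,3-diol (4-bromoresorcinol) | Oc1ccc(Br)c(O)c1 | starting material
2 | triisopropylsilyl chloride | CC(C)[Si](Cl)(C(C)C)C(C)C | starting material
3 | 1-bromo-2,4-bis(triisopropylsilyloxy)benzene | CC(C)[Si](Oc1ccc(Br)c(O[Si](C(C)C)(C(C)C)C(C)C)c1)(C(C)C)C(C)C | intermediate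
4 | 1-(2,4,6-trimethoxyphenyl)ethanone | COc1cc(OC)c(C(C)=O)c(OC)c1 | starting material
5 | 2-[2,4-bis(triisopropylsilyloxy)phenyl]-1-(2,4,6-trimethoxyphenyl)ethanone | COc1cc(OC)c(C(=O)Cc2ccc(O[Si](C(C)C)(C(C)C)C(C)C)cc2O[Si](C(C)C)(C(C)C)C(C)C)c(OC)c1 | intermediate
6 | 2-diazo-2-[2,4-bis(triisopropylsilyloxy)phenyl]-1-(2,4,6-trimethoxyphenyl)ethanone | COc1cc(OC)c(C(=O)C(=[N+]=[N-])c2ccc(O[Si](C(C)C)(C(C)C)C(C)C)cc2O[Si](C(C)C)(C(C)C)C(C)C)c(OC)c1 | intermediate
7 | racemic 3-[2,4-bis(triisopropylsilyloxy)phenyl]-5,7-dimethoxy-2,3-dihydro-4H-chromen-4-one | COc1cc(OC)c2c(c1)OCC(c1ccc(O[Si](C(C)C)(C(C)C)C(C)C)cc1O[Si](C(C)C)(C(C)C)C(C)C)C2=O | intermediate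
8 | 3-[2,4-bis(triisopropylsilyloxy)phenyl]-5,7-dimethoxy-4H-chromen-4-one | COc1cc(OC)c2c(=O)c(-c3ccc(O[Si](C(C)C)(C(C)C)C(C)C)cc3O[Si](C(C)C)(C(C)C)C(C)C)coc2c1 | intermediate
9 | 3-(2,4-dihydroxyphenyl)-5,7-dimethoxy-4H-chromen-4-one | COc1cc(OC)c2c(=O)c(-c3ccc(O)cc3O)coc2c1 | intermediate
10 | 3-(2,4-dihydroxyphenyl)-5,7-dihydroxy-4H-chromen-4-one (2'-hydroxygenistein) | Oc1cc(O)c2c(=O)c(-c3ccc(O)cc3O)coc2c1 | intermediate
11 | 1-bromo-3-methylbut-2-ene (prenyl bromide) | CC(C)=CCBr | starting material
12 | 3-(2,4-dihydroxyphenyl)-5-hydroxy-7-(3-methylbut-2-enyloxy)-4H-chromen-4-one | CC(C)=CCOc1cc(O)c2c(=O)c(-c3ccc(O)cc3O)coc2c1 | target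

## Step count and risk

Total step count: 8. Longest linear sequence: 8 steps (1 → 3 → 5 → 6 → 7 → 8 → 9 → 10 → 12); ketone 4 enters in step 2.

Least certain steps:

Step 4 (key step, proposed new method). The carbene may be captured by the lone pair of the ortho methoxy oxygen instead of its C–H bond, followed by a methyl shift to a benzofuranone. It may also undergo Wolff rearrangement, dimerise, or insert into an isopropyl C–H bond of the 2'-silyl group. None of these paths is excluded by precedent for a six-ring closure onto an aryl methyl ether. The fallback sets out from deoxybenzoin 5, closes ring C by known chemistry and takes C2 from a formamide acetal instead of the methoxy group. BCl3 in CH2Cl2 at −78 to 0 °C removes one of the two equivalent ortho methyl groups with chelation to the ketone and should give 2-[2,4-bis(triisopropylsilyloxy)phenyl]-1-(2-hydroxy-4,6-dimethoxyphenyl)ethanone F1. Heating F1 with N,N-dimethylformamide dimethyl acetal in toluene should form the enaminone 3-(dimethylamino)-2-[2,4-bis(triisopropylsilyloxy)phenyl]-1-(2-hydroxy-4,6-dimethoxyphenyl)prop-2-en-1-one F2, whose phenol adds to the enamine carbon and expels dimethylamine. The fallback comes back to the route at isoflavone 8, bypassing 6 and 7.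

Step 2. Oxidative addition and reductive elimination may be slow at the electron-rich bromide with its bulky ortho silyloxy group. At 100 °C the base, or the product enolate through an O-to-O silyl shift, may strip the 2'-silyl group. The fallback moves the silylation behind the C–C bond formation and sets out from 1 and 4. Benzyl bromide and K2CO3 in DMF convert 1 into 1-bromo-2,4-bis(benzyloxy)benzene F3. F3 is coupled with 4 under the same palladium catalysis with NaOC(CH3)3 as base (the benzyl ethers are inert to it), giving 2-[2,4-bis(benzyloxy)phenyl]-1-(2,4,6-trimethoxyphenyl)ethanone F4. Hydrogenolysis (H2, palladium on carbon, ethyl acetate) gives 2-(2,4-dihydroxyphenyl)-1-(2,4,6-trimethoxyphenyl)ethanone F5. Silylation of F5 with 2 and imidazole comes back to the route at 5.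

Step 3. Deprotonation of the CH2 between an electron-rich ring and a twisted, weakly activating ketone may be slow, and the amidine base may meanwhile attack the aryl silyl ethers, so the transfer could stall or proceed with desilylation. The fallback sets out from 5 and activates the methylene by acylation before the transfer. LiN(SiMe3)2 in THF at −78 °C followed by 2,2,2-trifluoroethyl trifluoroacetate gives 4,4,4-trifluoro-2-[2,4-bis(triisopropylsilyloxy)phenyl]-1-(2,4,6-trimethoxyphenyl)butane-1,3-dione F6. Methanesulfonyl azide with triethylamine in wet MeCN then transfers the diazo group with loss of the trifluoroacetyl group. The fallback comes back to the route at 6.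

Step 8. Alkylation may not stop at O7. Proton exchange between the product and unreacted phenoxides, or a smaller acidity gap than assumed for the resorcinol ring B, could lead to alkylation at O4' or O2' and to C-prenylation of ring A. The fallback sets out from 10 and replaces acidity control by protecting-group control.
- Acetic anhydride in pyridine gives 5,7,2',4'-tetraacetoxyisoflavone F7.
- Thiophenol and imidazole in N-methylpyrrolidone at 0 °C remove the most activated ester, giving 5,2',4'-triacetoxy-7-hydroxyisoflavone F8.
- A Mitsunobu reaction of F8 with 3-methylbut-2-en-1-ol, PPh3 and diisopropyl azodicarboxylate in THF gives 5,2',4'-triacetoxy-7-(3-methylbut-2-enyloxy)isoflavone F9.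
- K2CO3 in methanol at 0 °C removes the three acetates and comes back to the route at target 12.

## Further compounds

F1 | step 4 | 2-[2,4-bis(triisopropylsilyloxy)phenyl]-1-(2-hydroxy-4,6-dimethoxyphenyl)ethanone | COc1cc(O)c(C(=O)Cc2ccc(O[Si](C(C)C)(C(C)C)C(C)C)cc2O[Si](C(C)C)(C(C)C)C(C)C)c(OC)c1
F2 | step 4 | 3-(dimethylamino)-2-[2,4-bis(triisopropylsilyloxy)phenyl]-1-(2-hydroxy-4,6-dimethoxyphenyl)prop-2-en-1-one (alkene geometry not fixed, either isomer cyclises) | COc1cc(O)c(C(=O)C(=CN(C)C)c2ccc(O[Si](C(C)C)(C(C)C)C(C)C)cc2O[Si](C(C)C)(C(C)C)C(C)C)c(OC)c1
F3 | step 2 | 1-bromo-2,4-bis(benzyloxy)benzene | Brc1ccc(OCc2ccccc2)cc1OCc1ccccc1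
F4 | step 2 | 2-[2,4-bis(benzyloxy)phenyl]-1-(2,4,6-trimethoxyphenyl)ethanone | COc1cc(OC)c(C(=O)Cc2ccc(OCc3ccccc3)cc2OCc2ccccc2)c(OC)c1
F5 | step 2 | 2-(2,4-dihydroxyphenyl)-1-(2,4,6-trimethoxyphenyl)ethanone | COc1cc(OC)c(C(=O)Cc2ccc(O)cc2O)c(OC)c1
F6 | step 3 | 4,4,4-trifluoro-2-[2,4-bis(triisopropylsilyloxy)phenyl]-1-(2,4,6-trimethoxyphenyl)butane-1,3-dione | COc1cc(OC)c(C(=O)C(C(=O)C(F)(F)F)c2ccc(O[Si](C(C)C)(C(C)C)C(C)C)cc2O[Si](C(C)C)(C(C)C)C(C)C)c(OC)c1
F7 | step 8 | 5,7,2',4'-tetraacetoxyisoflavone | CC(=O)Oc1cc(OC(C)=O)c2c(=O)c(-c3ccc(OC(C)=O)cc3OC(C)=O)coc2c1
F8 | step 8 | 5,2',4'-triacetoxy-7-hydroxyisoflavone | CC(=O)Oc1cc(O)cc2occ(-c3ccc(OC(C)=O)cc3OC(C)=O)c(=O)c12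
F9 | step 8 | 5,2',4'-triacetoxy-7-(3-methylbut-2-enyloxy)isoflavone | CC(C)=CCOc1cc(OC(C)=O)c2c(=O)c(-c3ccc(OC(C)=O)cc3OC(C)=O)coc2c1
A1 | alternative 1 | 2',4'-bis(allyloxy)-5-fluoro-7-(3-methylbut-2-enyloxy)isoflavone | CC(C)=CCOc1cc(F)c2c(=O)c(-c3ccc(OCC=C)cc3OCC=C)coc2c1
A2 | alternative 1 | 2,6-difluoro-4-(3-methylbut-2-enyloxy)benzoyl chloride | CC(C)=CCOc1cc(F)c(C(Cl)=O)c(F)c1
A3 | alternative 1 | 4-[(E)-2-[2,4-bis(allyloxy)phenyl]ethenyl]morpholine | C=CCOc1ccc(/C=C/N2CCOCC2)c(OCC=C)c1
A4 | alternative 2 | 2',4'-bis(tert-butyldimethylsilyloxy)-5-hydroxy-7-(3-methylbut-2-enyloxy)isoflavone | CC(C)=CCOc1cc(O)c2c(=O)c(-c3ccc(O[Si](C)(C)C(C)(C)C)cc3O[Si](C)(C)C(C)(C)C)coc2c1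
A5 | alternative 2 | (E)-1-[2,6-dihydroxy-4-(3-methylbut-2-enyloxy)phenyl]-3-(dimethylamino)prop-2-en-1-one | CC(C)=CCOc1cc(O)c(C(=O)/C=C/N(C)C)c(O)c1
A6 | alternative 2 | 1,3-bis(tert-butyldimethylsilyloxy)benzene | CC(C)(C)[Si](C)(C)Oc1cccc(O[Si](C)(C)C(C)(C)C)c1
A7 | alternative 3 | 5,7,2',4'-tetramethoxyisoflavone | COc1cc(OC)c2c(=O)c(-c3ccc(OC)cc3OC)coc2c1
A8 | alternative 3 | 3,5-dimethoxy-2-(trimethylsilyl)phenyl trifluoromethanesulfonate | COc1cc(OC)c([Si](C)(C)C)c(OS(=O)(=O)C(F)(F)F)c1
A9 | alternative 3 | methyl 2-(2,4-dimethoxyphenyl)-3-oxopropanoate | COC(=O)C(C=O)c1ccc(OC)cc1OC
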